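Ring A is the benzyl ring, numbered as in the target (carbon 1 bears the CH2), ring B the aryl ring on the α-carbon. The route rests on forming the two C–Br bonds at ring A carbons 2 and 3 last. The key step exploits the guaiacol-type ring A of its precursor: carbon 3 lies ortho to the free hydroxyl on carbon 4 and carbon 2 para to the benzyl ether on carbon 5, so two equivalents of bromine substitute both in one operation, while ring B (3-acetoxy, 4-methoxy, 5-bromo) stays inert and the α-stereocenter is untouched. The precursor, a methyl (R)-2,3-diarylpropanoate, comes from Perkin condensation and iridium-catalysed asymmetric hydrogenation; BCl3 then methanol unmasks the target.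

Key step: step 10

Remark: the α-carbon (carbon 2 of the propanoate chain) is R in the target and in every chiral intermediate (CO2R > aryl > CH2Ar > H); ring B has an isovanillin-type pattern (hydroxyl at position 3, methoxy at position 4), so its aldehyde is made by 4-O-methylation of 3-bromo-4,5-dihydroxybenzaldehyde, assumed to be a catalogue compound, and not from a vanillin-type (4-hydroxy-3-methoxy) aldehyde.

Step 1
Reactants: 1 3-bromo-4,5-dihydroxybenzaldehyde; 2 iodomethane
Product: 3 3-bromo-5-hydroxy-4-methoxybenzaldehyde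
Conditions: MeI (1.1 equiv), Li2CO3 (1.2 equiv), DMF, 40 °C
Reagents that add atoms: iodomethane, CI
Why: Williamson O-methylation: the 4-hydroxyl, para to the formyl group and ortho to bromine, is much the more acidic phenol, so the weak base Li2CO3 forms only its phenoxide and MeI alkylates that oxygen, as in the known 4-O-selective alkylations of protocatechualdehydes.

Step 2
Reactants: 3 3-bromo-5-hydroxy-4-methoxybenzaldehyde; 4 N-acetylglycine; 5 acetic anhydride
Product: 6 (Z)-4-(3-acetoxy-5-bromo-4-methoxybenzylidene)-2-methyloxazol-5(4H)-one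
Conditions: N-acetylglycine (1.2 equiv), NaOAc (1.2 equiv), Ac2O, 100 °C
Reagents that add atoms: N-acetylglycine, CC(=O)NCC(O)=O; acetic anhydride, CC(=O)OC(C)=O
Why: Erlenmeyer–Plöchl azlactone synthesis: acetic anhydride cyclises N-acetylglycine to 2-methyloxazol-5(4H)-one, whose acidic ring CH2 condenses with the aldehyde to the thermodynamically preferred Z-benzylidene azlactone, while the phenol is acetylated in the same pot.

Step 3
Reactants: 6 (Z)-4-(3-acetoxy-5-bromo-4-methoxybenzylidene)-2-methyloxazol-5(4H)-one; 7 hydrogen peroxide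
Product: 9 2-(3-bromo-5-hydroxy-4-methoxyphenyl)acetic acid, via arylpyruvic acid 8 (not isolated)
Conditions: 10% aq NaOH, reflux; then 30% H2O2, 0 °C → rt; then HCl to pH 1
Reagents that add atoms: water, O; hydrogen peroxide, OO
Why: Hot aqueous NaOH opens the azlactone, cleaves the enamide and the aryl acetate and leaves the arylpyruvate 8, which hydrogen peroxide converts by nucleophilic addition to the keto group and loss of CO2 (oxidative decarboxylation of an α-keto acid) into the arylacetic acid, the classical azlactone route to phenolic arylacetic acids.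

Step 4
Reactants: 10 3,4-dihydroxybenzaldehyde; 11 chloromethyl methyl ether
Product: 12 3-hydroxy-4-(methoxymethoxy)benzaldehyde
Conditions: MOMCl (1.05 equiv), K2CO3 (1.1 equiv), acetone, 0 °C → rt
Reagents that add atoms: chloromethyl methyl ether, COCCl
Why: Regioselective Williamson-type alkylation: only the 4-hydroxyl, para to the formyl group, is ionised by K2CO3 under these conditions, so one equivalent of MOMCl should give the 4-O-MOM ether.

Step 5
Reactants: 12 3-hydroxy-4-(methoxymethoxy)benzaldehyde; 13 benzyl bromide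
Product: 14 3-(benzyloxy)-4-(methoxymethoxy)benzaldehyde
Conditions: BnBr (1.2 equiv), K2CO3 (1.5 equiv), DMF, rt
Reagents that add atoms: benzyl bromide, BrCc1ccccc1
Why: Williamson benzylation of the remaining phenol under standard carbonate conditions, to which the MOM acetal and the aldehyde are inert.

Step 6
Reactants: 9 2-(3-bromo-5-hydroxy-4-methoxyphenyl)acetic acid; 14 3-(benzyloxy)-4-(methoxymethoxy)benzaldehyde; 5 acetic anhydride
Product: 15 (E)-2-(3-acetoxy-5-bromo-4-methoxyphenyl)-3-[3-(benzyloxy)-4-(methoxymethoxy)phenyl]prop-2-enoic acid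
Conditions: Ac2O (5 equiv), Et3N (2.5 equiv), 110 °C; then H2O, 60 °C; aq citric acid to pH 4
Reagents that add atoms: acetic anhydride, CC(=O)OC(C)=O
Why: Perkin condensation (Oglialoro variant): the mixed anhydride of the arylacetic acid is enolised by Et3N, adds to the aldehyde and loses acetate to give the thermodynamically favoured E acid with the two aryl groups cis, the ring B phenol being acetylated on the way and the amine-buffered medium sparing the MOM and benzyl ethers.

Step 7
Reactants: 15 (E)-2-(3-acetoxy-5-bromo-4-methoxyphenyl)-3-[3-(benzyloxy)-4-(methoxymethoxy)phenyl]prop-2-enoic acid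
Product: 16 (R)-2-(3-acetoxy-5-bromo-4-methoxyphenyl)-3-[3-(benzyloxy)-4-(methoxymethoxy)phenyl]propanoic acid
Conditions: H2 (6 atm), [Ir(cod)(SIPHOX)]B[3,5-(CF3)2C6H3]4 (1 mol %), Et3N (0.5 equiv), MeOH, 30 °C
Reagents that add atoms: none
Why: Carboxylate-directed asymmetric hydrogenation of an α-substituted cinnamic acid, a known substrate class for iridium complexes of chiral spirobiindane phosphine–oxazoline (SIPHOX) ligands: the bound carboxylate holds the alkene in the chiral pocket and both hydrogens are delivered syn to one face, which sets the α-stereocenter, the ligand antipode being the one that gives the (R)-acid (sense to be verified on a trial run by chiral HPLC and optical rotation), while the homogeneous catalyst should leave the aryl bromide, benzyl ether, MOM acetal and aryl acetate intact.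

Step 8
Reactants: 16 (R)-2-(3-acetoxy-5-bromo-4-methoxyphenyl)-3-[3-(benzyloxy)-4-(methoxymethoxy)phenyl]propanoic acid; 17 (trimethylsilyl)diazomethane
Product: 18 methyl (R)-2-(3-acetoxy-5-bromo-4-methoxyphenyl)-3-[3-(benzyloxy)-4-(methoxymethoxy)phenyl]propanoate
Conditions: TMSCHN2 (1.2 equiv), toluene/MeOH (4:1), 0 °C
Reagents that add atoms: (trimethylsilyl)diazomethane, C[Si](C)(C)C=[N+]=[N-]
Why: Esterification with TMSCHN2 in methanol (methyl transfer through the diazonium ion formed by protonation) is fast for the carboxylic acid under neutral conditions, so the α-aryl stereocenter cannot epimerise and the aryl acetate is not touched.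

Step 9
Reactants: 18 methyl (R)-2-(3-acetoxy-5-bromo-4-methoxyphenyl)-3-[3-(benzyloxy)-4-(methoxymethoxy)phenyl]propanoate
Product: 19 methyl (R)-2-(3-acetoxy-5-bromo-4-methoxyphenyl)-3-[3-(benzyloxy)-4-hydroxyphenyl]propanoate
Conditions: ZnBr2 (1.0 equiv), n-PrSH (2.0 equiv), CH2Cl2, 0 °C → rt
Reagents that add atoms: none
Why: Lewis-acid-assisted acetal cleavage: ZnBr2 activates the MOM group and the soft thiol traps the oxocarbenium fragment as an O,S-acetal within minutes, a method known to spare benzyl ethers, aryl acetates and esters and not basic enough to touch the α-carbon.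

Step 10
Reactants: 19 methyl (R)-2-(3-acetoxy-5-bromo-4-methoxyphenyl)-3-[3-(benzyloxy)-4-hydroxyphenyl]propanoate; 20 bromine
Product: 22 methyl (R)-2-(3-acetoxy-5-bromo-4-methoxyphenyl)-3-[5-(benzyloxy)-2,3-dibromo-4-hydroxyphenyl]propanoate, via ring A monobromide 21 (not isolated)
Conditions: Br2 (2.05 equiv), NaOAc (2.5 equiv), AcOH/CH2Cl2 (1:1), 0 °C → rt
Reagents that add atoms: bromine, BrBr
Why: Each bromine enters by electrophilic aromatic substitution through an arenium ion, first at ring A carbon 3 ortho to the free hydroxyl on carbon 4 to give 21 and then at carbon 2, the only carbon para to an oxygen donor (the benzyl ether on carbon 5), and the opposite order of attack would converge on the same 2,3-dibromide. The closest known reaction is the stepwise bromination of vanillin to 5-bromovanillin and on to 5,6-dibromovanillin, which follows the same ortho-to-hydroxyl then para-to-alkoxy pattern. No ring is closed and no stereocenter is formed, and the α-carbon is not enolised in the buffered, weakly acidic medium. The step needs site selectivity within ring A (carbons 2 and 3 over carbon 6) and chemoselectivity over ring B. Carbon 6 of ring A is meta to the hydroxyl, ortho only to the weaker donor and wedged between the benzyloxy group and the side chain, while ring B has the oxygen on its carbon 3 acetylated and no free carbon ortho or para to the methoxy group on its carbon 4. Sodium acetate takes up the hydrogen bromide, which protects the benzyl ether, and the charge is held at two equivalents to avoid a third substitution at carbon 6.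

Step 11
Reactants: 22 methyl (R)-2-(3-acetoxy-5-bromo-4-methoxyphenyl)-3-[5-(benzyloxy)-2,3-dibromo-4-hydroxyphenyl]propanoate
Product: 24 methyl (R)-2-(3-bromo-5-hydroxy-4-methoxyphenyl)-3-(2,3-dibromo-4,5-dihydroxyphenyl)propanoate, via debenzylated aryl acetate 23 (not isolated)
Conditions: BCl3 (4 equiv), C6HMe5 (4 equiv), CH2Cl2, −78 °C; then MeOH, −78 °C → 40 °C
Reagents that add atoms: none
Why: BCl3 coordinates the benzyl ether oxygen and the benzyl cation is taken up by pentamethylbenzene (Lewis-acid debenzylation with a cation scavenger, which at −78 °C should leave the aryl bromides and the ring B methyl ether alone), and the methanol quench liberates HCl, which removes the ring B acetate by acid-catalysed transesterification that is degenerate for the methyl ester and harmless to the stereocenter.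

Compound list
1 | 3-bromo-4,5-dihydroxybenzaldehyde | O=Cc1cc(O)c(O)c(Br)c1 | starting material
2 | iodomethane | CI | starting material
3 | 3-bromo-5-hydroxy-4-methoxybenzaldehyde | COc1c(O)cc(C=O)cc1Br | intermediate
4 | N-acetylglycine | CC(=O)NCC(O)=O | starting material
5 | acetic anhydride | CC(=O)OC(C)=O | starting material
6 | (Z)-4-(3-acetoxy-5-bromo-4-methoxybenzylidene)-2-methyloxazol-5(4H)-one | CC1=N/C(=C\c2cc(OC(C)=O)c(OC)c(Br)c2)C(=O)O1 | intermediate
7 | hydrogen peroxide | OO | starting material
8 | 3-(3-bromo-5-hydroxy-4-methoxyphenyl)-2-oxopropanoic acid | COc1c(O)cc(CC(=O)C(O)=O)cc1Br | intermediate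
9 | 2-(3-bromo-5-hydroxy-4-methoxyphenyl)acetic acid | COc1c(O)cc(CC(O)=O)cc1Br | intermediate
10 | 3,4-dihydroxybenzaldehyde | O=Cc1ccc(O)c(O)c1 | starting material
11 | chloromethyl methyl ether | COCCl | starting material
12 | 3-hydroxy-4-(methoxymethoxy)benzaldehyde | COCOc1ccc(C=O)cc1O | intermediate
13 | benzyl bromide | BrCc1ccccc1 | starting material
14 | 3-(benzyloxy)-4-(methoxymethoxy)benzaldehyde | COCOc1ccc(C=O)cc1OCc1ccccc1 | intermediate
15 | (E)-2-(3-acetoxy-5-bromo-4-methoxyphenyl)-3-[3-(benzyloxy)-4-(methoxymethoxy)phenyl]prop-2-enoic acid | OC(=O)/C(=C/c1ccc(OCOC)c(OCc2ccccc2)c1)c1cc(OC(C)=O)c(OC)c(Br)c1 | intermediate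
16 | (R)-2-(3-acetoxy-5-bromo-4-methoxyphenyl)-3-[3-(benzyloxy)-4-(methoxymethoxy)phenyl]propanoic acid | OC(=O)[C@H](Cc1ccc(OCOC)c(OCc2ccccc2)c1)c1cc(OC(C)=O)c(OC)c(Br)c1 | intermediate
17 | (trimethylsilyl)diazomethane | C[Si](C)(C)C=[N+]=[N-] | starting material
18 | methyl (R)-2-(3-acetoxy-5-bromo-4-methoxyphenyl)-3-[3-(benzyloxy)-4-(methoxymethoxy)phenyl]propanoate | COC(=O)[C@H](Cc1ccc(OCOC)c(OCc2ccccc2)c1)c1cc(OC(C)=O)c(OC)c(Br)c1 | intermediate
19 | methyl (R)-2-(3-acetoxy-5-bromo-4-methoxyphenyl)-3-[3-(benzyloxy)-4-hydroxyphenyl]propanoate | COC(=O)[C@H](Cc1ccc(O)c(OCc2ccccc2)c1)c1cc(OC(C)=O)c(OC)c(Br)c1 | intermediate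
20 | bromine | BrBr | starting material
21 | methyl (R)-2-(3-acetoxy-5-bromo-4-methoxyphenyl)-3-[3-(benzyloxy)-5-bromo-4-hydroxyphenyl]propanoate | COC(=O)[C@H](Cc1cc(Br)c(O)c(OCc2ccccc2)c1)c1cc(OC(C)=O)c(OC)c(Br)c1 | intermediate
22 | methyl (R)-2-(3-acetoxy-5-bromo-4-methoxyphenyl)-3-[5-(benzyloxy)-2,3-dibromo-4-hydroxyphenyl]propanoate | COC(=O)[C@H](Cc1cc(OCc2ccccc2)c(O)c(Br)c1Br)c1cc(OC(C)=O)c(OC)c(Br)c1 | intermediate
23 | methyl (R)-2-(3-acetoxy-5-bromo-4-methoxyphenyl)-3-(2,3-dibromo-4,5-dihydroxyphenyl)propanoate | COC(=O)[C@H](Cc1cc(O)c(O)c(Br)c1Br)c1cc(OC(C)=O)c(OC)c(Br)c1 | intermediate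
24 | methyl (R)-2-(3-bromo-5-hydroxy-4-methoxyphenyl)-3-(2,3-dibromo-4,5-dihydroxyphenyl)propanoate | COC(=O)[C@H](Cc1cc(O)c(O)c(Br)c1Br)c1cc(O)c(OC)c(Br)c1 | target

Total step count: 11. Longest linear sequence: 9 steps (steps 1–3 and 6–11, from 1).

Steps most likely to fail

Step 7. The catalyst may discriminate the two alkene faces poorly or turn over slowly on this hindered trisubstituted acid, and the ring B aryl acetate may be slowly methanolysed in the amine-containing methanol. The fallback replaces asymmetric catalysis by resolution and keeps the acetate out of basic methanol. Setting out from 15, TMSCHN2 (toluene/MeOH, 0 °C) should give methyl (E)-2-(3-acetoxy-5-bromo-4-methoxyphenyl)-3-[3-(benzyloxy)-4-(methoxymethoxy)phenyl]prop-2-enoate F1. Hydrogenation with the achiral catalyst [Ir(cod)(PCy3)(py)]PF6 (5 mol %, H2 50 atm, CH2Cl2, rt) should give racemic methyl 2-(3-acetoxy-5-bromo-4-methoxyphenyl)-3-[3-(benzyloxy)-4-(methoxymethoxy)phenyl]propanoate F2. Preparative supercritical-fluid chromatography on an amylose tris(3,5-dimethylphenylcarbamate) phase would separate F2 into the (R)-ester 18, where the route is rejoined, and methyl (S)-2-(3-acetoxy-5-bromo-4-methoxyphenyl)-3-[3-(benzyloxy)-4-(methoxymethoxy)phenyl]propanoate F3, which is set aside.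

Step 10. The second substitution may lose site control (attack at ring A carbon 6 or a third bromination), the reaction may stall at the monobromide, or hydrogen bromide may begin to cleave the benzyl ether. The fallback uses two single brominations, each steered by a different oxygen. Setting out from 18, NBS (1.05 equiv) in MeCN at 0 °C should brominate only ring A carbon 2, the one carbon para to an ether oxygen while the oxygen on carbon 4 is still a MOM ether, giving methyl (R)-2-(3-acetoxy-5-bromo-4-methoxyphenyl)-3-[5-(benzyloxy)-2-bromo-4-(methoxymethoxy)phenyl]propanoate F4. ZnBr2 and n-PrSH in CH2Cl2 should then free the hydroxyl on carbon 4 to give methyl (R)-2-(3-acetoxy-5-bromo-4-methoxyphenyl)-3-[5-(benzyloxy)-2-bromo-4-hydroxyphenyl]propanoate F5. One equivalent of Br2 (NaOAc, AcOH/CH2Cl2, 0 °C) should enter ortho to that hydroxyl at carbon 3, rejoining the route at 22.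

Step 6. The condensation may stall with the electron-rich aldehyde, give E/Z mixtures or decarboxylate to the stilbene, and the MOM acetal may be exchanged for acetate in hot anhydride, which would leave two indistinguishable aryl acetates. The fallback is a base-mediated ester condensation in place of the anhydride method. Setting out from 9, Fischer esterification (MeOH, H2SO4 cat., reflux) should give methyl 2-(3-bromo-5-hydroxy-4-methoxyphenyl)acetate F6. Condensation of F6 with 14 under NaOMe (3 equiv) in MeOH at reflux, then aqueous NaOH and acidification with HCl to pH 4, should give (E)-3-[3-(benzyloxy)-4-(methoxymethoxy)phenyl]-2-(3-bromo-5-hydroxy-4-methoxyphenyl)prop-2-enoic acid F7. Acetylation of the ring B phenol (Ac2O, pyridine, rt, then water) returns to the route at 15.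

Further compounds
F1 | step 7 | methyl (E)-2-(3-acetoxy-5-bromo-4-methoxyphenyl)-3-[3-(benzyloxy)-4-(methoxymethoxy)phenyl]prop-2-enoate | COC(=O)/C(=C/c1ccc(OCOC)c(OCc2ccccc2)c1)c1cc(OC(C)=O)c(OC)c(Br)c1
F2 | step 7 | racemic methyl 2-(3-acetoxy-5-bromo-4-methoxyphenyl)-3-[3-(benzyloxy)-4-(methoxymethoxy)phenyl]propanoate | COC(=O)C(Cc1ccc(OCOC)c(OCc2ccccc2)c1)c1cc(OC(C)=O)c(OC)c(Br)c1
F3 | step 7 | methyl (S)-2-(3-acetoxy-5-bromo-4-methoxyphenyl)-3-[3-(benzyloxy)-4-(methoxymethoxy)phenyl]propanoate | COC(=O)[C@@H](Cc1ccc(OCOC)c(OCc2ccccc2)c1)c1cc(OC(C)=O)c(OC)c(Br)c1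
F4 | step 10 | methyl (R)-2-(3-acetoxy-5-bromo-4-methoxyphenyl)-3-[5-(benzyloxy)-2-bromo-4-(methoxymethoxy)phenyl]propanoate | COC(=O)[C@H](Cc1cc(OCc2ccccc2)c(OCOC)cc1Br)c1cc(OC(C)=O)c(OC)c(Br)c1
F5 | step 10 | methyl (R)-2-(3-acetoxy-5-bromo-4-methoxyphenyl)-3-[5-(benzyloxy)-2-bromo-4-hydroxyphenyl]propanoate | COC(=O)[C@H](Cc1cc(OCc2ccccc2)c(O)cc1Br)c1cc(OC(C)=O)c(OC)c(Br)c1
F6 | step 6 | methyl 2-(3-bromo-5-hydroxy-4-methoxyphenyl)acetate | COC(=O)Cc1cc(O)c(OC)c(Br)c1
F7 | step 6 | (E)-3-[3-(benzyloxy)-4-(methoxymethoxy)phenyl]-2-(3-bromo-5-hydroxy-4-methoxyphenyl)prop-2-enoic acid | OC(=O)/C(=C/c1ccc(OCOC)c(OCc2ccccc2)c1)c1cc(O)c(OC)c(Br)c1
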